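## Retrosynthetic overview

1. Target (13Z)-6β,7α-diacetoxylabda-8,13-dien-15-ol ⇒ its 15-acetate (primary acetate removed last) ⇒ the 6β,7α,15-triol.
2. Triol ⇒ 7α-hydroxy-8-en-6-one ester (one LiAlH4 step gives 6β-OH and C15-OH) ⇒ 7-en-6-one (α-face hydroxylation of its ring B dienolate sets C7 and moves the alkene to C8=C9) ⇒ Δ7 bicyclic ester (allylic oxidation at C6).
3. Both rings ⇒ one proton-initiated, catalyst-controlled bicyclization of acyclic methyl (2Z,6E,10E)-geranylgeranoate, which already holds all 20 skeletal carbons. Ring A closes first (C4–C5 bond), then ring B (C9–C10 bond), ending by loss of H-7; the (2Z)-enoate stays out.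
4. Acyclic ester ⇒ ynoate + Me2CuLi (syn-carbocupration sets 13Z) ⇒ (2E,6E)-farnesyl bromide + propargyl dianion + methyl chloroformate.

Assumption: 1 and 2 are bought; labdane numbering is used (decalin C1–C10, side chain C11–C16, C17 on C8); "IDPi acid" means the enantiomer of a confined BINOL-derived N-triflyl imidodiphosphorimidate Brønsted acid that turns (3E,7E)-homofarnesol into (−)-ambrox, i.e. the one giving the 5S,10S decalin.

## Route

Step 1
Reactants: 1 (2E,6E)-farnesyl bromide; 2 propargyl bromide
Product: 5 methyl (6E,10E)-7,11,15-trimethylhexadeca-6,10,14-trien-2-ynoate, via 1,3-dilithiopropyne 3 (not isolated), via lithium acetylide 4 (not isolated)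
Conditions: 2, n-BuLi (2 equiv), TMEDA, Et2O, −78 °C; 1, −78 → 0 °C; ClCO2Me, −78 °C → rt
Reagents that add atoms: methyl chloroformate, COC(=O)Cl
Why: The sp3 carbanion of the propargyl dianion is the more nucleophilic site and displaces the primary allylic bromide by SN2 without touching the E-alkenes, and the surviving lithium acetylide is then C-acylated by the chloroformate (dianion alkylation, then acetylide carboxylation); no stereocentre is formed.

Step 2
Reactants: 5 methyl (6E,10E)-7,11,15-trimethylhexadeca-6,10,14-trien-2-ynoate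
Product: 7 methyl (2Z,6E,10E)-3,7,11,15-tetramethylhexadeca-2,6,10,14-tetraenoate, via alkenylcuprate 6 (not isolated)
Conditions: Me2CuLi (from CuBr·SMe2 + 2 MeLi), THF, −78 °C; aq. NH4Cl, −78 °C
Reagents that add atoms: lithium dimethylcuprate Me2CuLi, [Li+].C[Cu-]C
Why: Syn-carbocupration of the ynoate puts the new methyl and copper cis, and protonation with retention below −70 °C (before the alkenylcopper can equilibrate through the allenoate) gives the chain cis to the ester, i.e. the 2Z (later 13Z) enoate; conjugate addition of a Gilman cuprate to an alkynoate.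

Step 3
Reactants: 7 methyl (2Z,6E,10E)-3,7,11,15-tetramethylhexadeca-2,6,10,14-tetraenoate
Product: 8 methyl (13Z)-labda-7,13-dien-15-oate
Conditions: IDPi acid (5 mol %), (CF3)3COH, 0 °C
Reagents that add atoms: none
Why: Proposed new method: a catalytic asymmetric proton-initiated polyene bicyclization ended by proton loss instead of by an O-nucleophile; the confined acid protonates the terminal trisubstituted alkene, the (6E,10E)-chain folds chair–chair in the chiral pocket and both C–C bonds form by anti additions (Stork–Eschenmoser), which sets the trans-decalin with 10β-CH3, 5α-H and 9α-H in the 5S,10S sense fixed by the catalyst enantiomer, the C8 cation then loses the accessible axial 7α-H to the counter-anion to give the Δ7 alkene (Δ8(17) and Δ8(9) isomers expected as minor products, removable on AgNO3–silica), and the electron-poor (2Z)-enoate cannot act as a third nucleophile, so the cascade stops at two rings; the closest known reaction type is the IDPi-catalysed cyclization of homofarnesol to ambrox in fluorinated alcohols.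

Step 4
Reactants: 8 methyl (13Z)-labda-7,13-dien-15-oate
Product: 9 methyl (13Z)-6-oxolabda-7,13-dien-15-oate
Conditions: dirhodium tetracaprolactamate Rh2(cap)4 (1 mol %), t-BuOOH (5 equiv), K2CO3, CH2Cl2, rt
Reagents that add atoms: tert-butyl hydroperoxide, CC(C)(C)OO
Why: Allylic C–H oxidation by the tert-butylperoxyl radical chain attacks the ring CH2 next to the electron-rich trisubstituted Δ7 alkene (as in Δ5-steroid to 7-ketone oxidations), while the allylic positions of the electron-poor enoate react far more slowly; no stereocentre is formed and C5 keeps the stable trans fusion.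

Step 5
Reactants: 9 methyl (13Z)-6-oxolabda-7,13-dien-15-oate
Product: 11 methyl (13Z)-7α-hydroxy-6-oxolabda-8,13-dien-15-oate, via potassium dienolate 10 (not isolated)
Conditions: KN(SiMe3)2 (1.0 equiv), THF, −78 → −40 °C; 2-(phenylsulfonyl)-3-phenyloxaziridine, −78 °C; AcOH, −78 °C
Reagents that add atoms: 2-(phenylsulfonyl)-3-phenyloxaziridine, O=S(=O)(c1ccccc1)N1OC1c1ccccc1
Why: γ-Deprotonation at the axial 9α-H (syn to the carbonyl, giving the more substituted endocyclic dienolate) and electrophilic hydroxylation at the α-carbon C7 (Davis oxidation of an extended enolate) move the alkene to C8=C9, and because the β face is screened by the axial C10 and C4β methyls the oxygen arrives from the α face to give the 7α (7S) alcohol.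

Step 6
Reactants: 11 methyl (13Z)-7α-hydroxy-6-oxolabda-8,13-dien-15-oate
Product: 12 (13Z)-labda-8,13-diene-6β,7α,15-triol
Conditions: LiAlH4 (4 equiv), Et2O, −78 → 0 °C; then H2O, aq. NaOH
Reagents that add atoms: none
Why: LiAlH4 first forms the 7α-alkoxyaluminate, which delivers hydride to the α face of the C6 ketone, the same face left open by the two axial β methyls, so the axial 6β (6S) alcohol trans to 7α-OH results, and the same reagent reduces the enoate 1,2 to the allylic alcohol with the Z geometry kept; hydroxyl-directed and substrate-controlled hydride reduction.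

Step 7
Reactants: 12 (13Z)-labda-8,13-diene-6β,7α,15-triol
Product: 13 (13Z)-labda-8,13-diene-6β,7α,15-triyl triacetate
Conditions: Ac2O, DMAP, pyridine, 60 °C
Reagents that add atoms: acetic anhydride, CC(=O)OC(C)=O
Why: DMAP-catalysed acyl transfer esterifies all three hydroxyls, the hindered axial 6β-OH needing the forcing conditions; O-acylation touches no stereocentre.

Step 8
Reactants: 13 (13Z)-labda-8,13-diene-6β,7α,15-triyl triacetate
Product: 14 (13Z)-6β,7α-diacetoxylabda-8,13-dien-15-ol
Conditions: K2CO3 (0.3 equiv), MeOH, 0 °C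
Reagents that add atoms: none
Why: Base-catalysed transesterification (Zemplén-type methanolysis) is fastest by far at the unhindered primary allylic acetate, while the axial 6β- and 7α-acetates, flanked by the angular methyls and by each other, survive at 0 °C; no stereocentre is involved.

## Compound list

1 | (2E,6E)-farnesyl bromide, (2E,6E)-1-bromo-3,7,11-trimethyldodeca-2,6,10-triene | CC(C)=CCC/C(C)=C/CC/C(C)=C/CBr | starting material
2 | propargyl bromide, 3-bromoprop-1-yne | C#CCBr | starting material
3 | 1,3-dilithiopropyne | [Li]CC#C[Li] | intermediate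
4 | lithium acetylide of (5E,9E)-6,10,14-trimethylpentadeca-5,9,13-trien-1-yne | CC(C)=CCC/C(C)=C/CC/C(C)=C/CCC#C[Li] | intermediate
5 | methyl (6E,10E)-7,11,15-trimethylhexadeca-6,10,14-trien-2-ynoate | CC(C)=CCC/C(C)=C/CC/C(C)=C/CCC#CC(=O)OC | intermediate
6 | lithium methyl(alkenyl)cuprate from syn addition to 5: Cu on C2 cis to the new C3 methyl, chain cis to CO2Me | CC(C)=CCC/C(C)=C/CC/C(C)=C/CC/C(C)=C(/[Cu-]C)C(=O)OC.[Li+] | intermediate
7 | methyl (2Z,6E,10E)-3,7,11,15-tetramethylhexadeca-2,6,10,14-tetraenoate | CC(C)=CCC/C(C)=C/CC/C(C)=C/CC/C(C)=C\C(=O)OC | intermediate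
8 | methyl (13Z)-labda-7,13-dien-15-oate; 5S,9S,10S; trans-decalin with 5α-H, 9α-H, 10β-CH3 | CC1=CC[C@H]2C(C)(C)CCC[C@]2(C)[C@H]1CC/C(C)=C\C(=O)OC | intermediate
9 | methyl (13Z)-6-oxolabda-7,13-dien-15-oate; 5α-H, 9α-H, 10β-CH3 | CC1=CC(=O)[C@H]2C(C)(C)CCC[C@]2(C)[C@H]1CC/C(C)=C\C(=O)OC | intermediate
10 | potassium 6,8(9)-dienolate of 9 (potassium salt of methyl (13Z)-6-hydroxylabda-6,8,13-trien-15-oate); 5α-H, 10β-CH3 | [K+].[O-]C1=CC(C)=C(CC/C(C)=C\C(=O)OC)[C@@]2(C)CCCC(C)(C)[C@H]12 | intermediate
11 | methyl (13Z)-7α-hydroxy-6-oxolabda-8,13-dien-15-oate; 7S, 5α-H, 10β-CH3 | O=C1[C@@H](O)C(C)=C(CC/C(C)=C\C(=O)OC)[C@@]2(C)CCCC(C)(C)[C@H]12 | intermediate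
12 | (13Z)-labda-8,13-diene-6β,7α,15-triol; 5S,6S,7S,10S | O[C@@H]1[C@@H](O)C(C)=C(CC/C(C)=C\CO)[C@@]2(C)CCCC(C)(C)[C@H]12 | intermediate
13 | (13Z)-labda-8,13-diene-6β,7α,15-triyl triacetate | CC(=O)O[C@@H]1[C@@H](OC(C)=O)C(C)=C(CC/C(C)=C\COC(C)=O)[C@@]2(C)CCCC(C)(C)[C@H]12 | intermediate
14 | (13Z)-6β,7α-diacetoxylabda-8,13-dien-15-ol; 5S,6S,7S,10S | CC(=O)O[C@@H]1[C@@H](OC(C)=O)C(C)=C(CC/C(C)=C\CO)[C@@]2(C)CCCC(C)(C)[C@H]12 | target

## Step count and risks

Total steps: 8. Longest linear sequence: 8 steps (1 → 14).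

The three steps most likely to fail:

Step 3, the bicyclization. It is an untested extension: the enantioselectivity may be low without an H-bonding terminator, the cascade may stop at the monocycle, or the Δ8(9)/Δ8(17) isomers may dominate. Fallback: set out from 7 and change the initiator from a proton to an iodonium ion. N-Iodosuccinimide with a stoichiometric chiral BINOL-derived phosphoramidite promoter (toluene, −40 °C, ring B closed if needed with BF3·OEt2) gives methyl (13Z)-3β-iodolabda-7,13-dien-15-oate F1, with the iodine equatorial from anti addition in the chair fold. Radical deiodination (Bu3SnH, AIBN, benzene, 80 °C) then comes back to the route at 8.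

Step 5, the deconjugative hydroxylation. The base may take a C17 methyl proton, the oxidant may attack the γ-carbon C9, and 11 can isomerize to the diosphenol if not kept cold and neutral. Fallback: set out from 9 and accept γ-oxidation, then transpose.
- Equilibrating soft enolization (Me3SiOSO2CF3, Et3N, CH2Cl2, 0 °C) gives methyl (13Z)-6-(trimethylsilyloxy)labda-6,8,13-trien-15-oate F2.
- Peracid (mCPBA, NaHCO3, CH2Cl2, −20 °C) attacks its γ-terminus from the α face to give methyl (13Z)-9α-hydroxy-6-oxolabda-7,13-dien-15-oate F3.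
- NaBH4/CeCl3·7H2O (MeOH, −78 °C) adds hydride from the α face to give methyl (13Z)-6β,9α-dihydroxylabda-7,13-dien-15-oate F4.
- Catalytic Ph3SiOReO3 (Et2O, 0 °C) transposes the tertiary allylic alcohol suprafacially from 9α to 7α, with the alkene moving to the tetrasubstituted C8=C9 position, to give methyl (13Z)-6β,7α-dihydroxylabda-8,13-dien-15-oate F5.
- LiAlH4 reduction of the ester comes back to the route at 12.

Step 8, the selective deacetylation. The allylic 7α-acetate may be lost along with the primary one. Fallback: set out from 12 and mark the primary alcohol before acylation. TBSCl/imidazole (DMF, 0 °C) silylates only the primary allylic hydroxyl to give (13Z)-15-(tert-butyldimethylsilyloxy)labda-8,13-diene-6β,7α-diol F6. Ac2O/DMAP/pyridine (60 °C) gives (13Z)-15-(tert-butyldimethylsilyloxy)labda-8,13-diene-6β,7α-diyl diacetate F7, and HF·pyridine (THF, 0 °C) removes the silyl group to arrive at 14.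

Further compounds
F1 | step 3 | methyl (13Z)-3β-iodolabda-7,13-dien-15-oate | CC1=CC[C@H]2C(C)(C)[C@@H](I)CC[C@]2(C)[C@H]1CC/C(C)=C\C(=O)OC
F2 | step 5 | methyl (13Z)-6-(trimethylsilyloxy)labda-6,8,13-trien-15-oate | C[Si](C)(C)OC1=CC(C)=C(CC/C(C)=C\C(=O)OC)[C@@]2(C)CCCC(C)(C)[C@H]12
F3 | step 5 | methyl (13Z)-9α-hydroxy-6-oxolabda-7,13-dien-15-oate | CC1=CC(=O)[C@H]2C(C)(C)CCC[C@]2(C)[C@@]1(O)CC/C(C)=C\C(=O)OC
F4 | step 5 | methyl (13Z)-6β,9α-dihydroxylabda-7,13-dien-15-oate | CC1=C[C@@H](O)[C@H]2C(C)(C)CCC[C@]2(C)[C@@]1(O)CC/C(C)=C\C(=O)OC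
F5 | step 5 | methyl (13Z)-6β,7α-dihydroxylabda-8,13-dien-15-oate | O[C@@H]1[C@@H](O)C(C)=C(CC/C(C)=C\C(=O)OC)[C@@]2(C)CCCC(C)(C)[C@H]12
F6 | step 8 | (13Z)-15-(tert-butyldimethylsilyloxy)labda-8,13-diene-6β,7α-diol | O[C@@H]1[C@@H](O)C(C)=C(CC/C(C)=C\CO[Si](C)(C)C(C)(C)C)[C@@]2(C)CCCC(C)(C)[C@H]12
F7 | step 8 | (13Z)-15-(tert-butyldimethylsilyloxy)labda-8,13-diene-6β,7α-diyl diacetate | CC(=O)O[C@@H]1[C@@H](OC(C)=O)C(C)=C(CC/C(C)=C\CO[Si](C)(C)C(C)(C)C)[C@@]2(C)CCCC(C)(C)[C@H]12
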